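All runs are calculated on assumed constants.

I had no constants for this flask, so I read its time scales off the south-west run, which is this same flask followed for its first 50.0 s.

common to all: left-handed substrate 0.89 M; right-handed substrate 0.89 M; free catalyst 1 mol%; added ligand 46 mM
- south-west: reagent 3 equiv; the very flask that is asked about, followed so far
- flask: reagent 3.00 equiv; time 4.0 min

- south-west (time / s: left-handed substrate / %, right-handed substrate / %, left-handed product / %): 10.0: 46.5, 49.3, 4.4; 20.0: 44.6, 47.3, 8.0; 30.0: 43.1, 46.7, 10.7; 40.0: 41.4, 45.2, 13.0; 50.0: 41.3, 43.6, 14.6

(standard deviation of a reading: 0.3 percentage points)

- free catalyst is single-handed; left-handed substrate and right-handed substrate are mirror images of each other, charged as a racemate, each of them at the stated concentration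
- the numbers in the tables scatter by 0.3 percentage points (one standard deviation)
- an excess is the difference of the two amounts in percent of their sum
- an excess is below zero if the other one leads

* part of the left-handed substrate and right-handed substrate charged together that has reacted at 4.0 min
* excess of left-handed product over right-handed product in the product at 4.0 min
* excess of right-handed substrate over left-handed substrate among what is left of the two at 4.0 min

On the first rung I could read stood the two substrates. The right-handed one led by 2.8 percentage points at 10.0 s and by 2.3 points at 50.0 s, while the left-handed product grew from 4.4% to 14.6%, so I took them to turn into each other, as in a dynamic kinetic resolution.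

On the next rung I took the catalyst to fade: in the south-west run the last product gain read 36.4% of the first, though 84.9% of the substrates remained. The curve to watch is therefore the product's flattening.

The last rung I took to be the thinning of substrate and reagent, which I assumed the rate follows as a product. Dividing that out turns the reacted share c into a dose, 3 ln((1 − 2c/3)/(1 − c)), for this charge. Left-handed product was nearly all of what had reacted, so I used it as c, which gave 0.0457 at 10.0 s and 0.166 at 50.0 s.

I assumed that the dose in this flask grew in step with time at the start and levelled off late. Joining both ends as a hyperbola gave a half-way time of 97.1 s, a reading that carries the scatter of the two points behind it. At 4.0 min this gave 0.348, the worked dose, meaning progress with the thinning divided out, and so a reacted share of 27.0%.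

The forecast gave a reacted share of 27%, a product excess of 98% and a substrate excess of 5%, holding that “The catalyst is therefore dying or being inhibited”.

The flask gave a reacted share of 27.8%, a product excess of 92.8% and a substrate excess of 0.339%.

    free catalyst → spent catalyst (k = 0.167 /s)
    reagent + free catalyst + right-handed substrate → free catalyst + right-handed product (k = 0.194 /M²/s)
    reagent + free catalyst + left-handed substrate → free catalyst + left-handed product (k = 5.44 /M²/s)
    free catalyst + added ligand ⇌ idle complex, settled at all times (K = 340 /M)
    left-handed substrate ⇌ right-handed substrate (k = 0.0403 /s)

At 4.00 min the catalyst in this flask stood as 92.3% spent catalyst, 7.22% idle complex and 0.468% free catalyst. For the neighbour charged with 2.5 mol% of free catalyst, I scaled the worked dose by the loading to 0.871, which turned back into a reacted share of 50.2%. That neighbour stood at 50.8%.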